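The α-methylene-γ-butyrolactone (ring atoms O, C8, C7, C11, C12; C7/C8 are the fusion carbons, C11 bears the exocyclic CH2, C12 is the carbonyl) is read as one molecule of CO2 bridging the alkenyl carbon C11 and the carbinol carbon C8. The precursor is the complete furanone-bridged ten-membered ring, epoxy ester in place, with a 1-bromovinyl group on C7 and an inverted (8R)-mesylate. In one operation, nickel-catalysed reductive carboxylation forms C11–C12 and the new carboxylate closes O–C8 by SN2 inversion, setting the trans ring fusion. The macrocycle comes from a Paterson aldol, an Evans–Tishchenko reduction that installs the ester, furanone formation and ring-closing metathesis.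

Key step: step 19

Numbering used in names and Why lines (germacrane type): C1 furanone carbonyl carbon; C2 furanone CH; C3 furanone carbon bonded to the ring oxygen and to C4; C4=C5 ring alkene (C15 is the methyl on C4); C6 carbon bearing the ester oxygen; C7 and C8 lactone fusion carbons (C8 bears the lactone oxygen); C9 CH2; C10 quaternary carbon bonded to the furanone oxygen (C14 is its methyl); C11, C12, C13 lactone α-carbon, carbonyl carbon and exocyclic CH2.

Assumption: (−)-Ipc2BOTf (from (+)-α-pinene) is written as the enantiomer of the boron reagent that leads from 12 to 15; if the facial sense is the opposite, the (+)-reagent serves in the same step.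

Step 1
Reactants: 1 (E)-2-methylbut-2-en-1-ol
Product: 2 [(2R,3R)-2,3-dimethyloxiran-2-yl]methanol
Conditions: Ti(OiPr)4 (10 mol %), D-(−)-DET (12 mol %), t-BuOOH, 4 Å MS, CH2Cl2, −20 °C
Reagents that add atoms: tert-butyl hydroperoxide CC(C)(C)OO
Why: Sharpless asymmetric epoxidation of the E-allylic alcohol, in which the D-tartrate catalyst should deliver oxygen to the face that gives the (2R,3R)-epoxide while the cis relation of the two methyl groups follows from the E-alkene.

Step 2
Reactants: 2 [(2R,3R)-2,3-dimethyloxiran-2-yl]methanol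
Product: 3 (2S,3R)-2,3-dimethyloxirane-2-carbaldehyde
Conditions: TEMPO (10 mol %), PhI(OAc)2, CH2Cl2, rt; the solution is used directly
Reagents that add atoms: none
Why: TEMPO-catalysed oxoammonium oxidation stops at the aldehyde and leaves the epoxide alone, and the quaternary α-carbon cannot epimerise.

Step 3
Reactants: 4 (S)-(2-methyloxiran-2-yl)methanol; 5 vinylmagnesium bromide
Product: 6 (R)-2-methylpent-4-ene-1,2-diol
Conditions: 5 (3 equiv), CuBr·SMe2 (10 mol %), THF, −40 → 0 °C; aq NH4Cl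
Reagents that add atoms: none
Why: Copper-catalysed Grignard opening of the 2,2-disubstituted epoxide at its unhindered CH2 carbon, which leaves the chiral-pool quaternary centre (later C10) untouched, the descriptor changing from S to R only through the ranking of the groups.

Step 4
Reactants: 6 (R)-2-methylpent-4-ene-1,2-diol
Product: 7 (R)-2,2,4-trimethyl-4-(prop-2-en-1-yl)-1,3-dioxolane
Conditions: Me2C(OMe)2, PPTS (cat.), CH2Cl2, rt
Reagents that add atoms: 2,2-dimethoxypropane COC(C)(C)OC
Why: Acid-catalysed transketalisation masks the primary and tertiary hydroxyl groups (C1–O and C10–O) as an acetonide.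

Step 5
Reactants: 7 (R)-2,2,4-trimethyl-4-(prop-2-en-1-yl)-1,3-dioxolane
Product: 9 2-[(4R)-2,2,4-trimethyl-1,3-dioxolan-4-yl]acetaldehyde, via secondary ozonide 8 (not isolated)
Conditions: O3, CH2Cl2, −78 °C; then PPh3, −78 °C → rt
Reagents that add atoms: ozone [O-][O+]=O
Why: Ozonolysis with reductive work-up cleaves the only alkene to the aldehyde that becomes C8.

Step 6
Reactants: 9 2-[(4R)-2,2,4-trimethyl-1,3-dioxolan-4-yl]acetaldehyde; 10 2,3-dibromoprop-1-ene
Product: 11 4-bromo-1-[(4R)-2,2,4-trimethyl-1,3-dioxolan-4-yl]pent-4-en-2-ol (both carbinol epimers)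
Conditions: In powder, THF/H2O (1:1), rt
Reagents that add atoms: none
Why: Indium-mediated Barbier allylation brings in the 2-bromoallyl unit (C7, C11, C13) under neutral aqueous conditions, and the new carbinol needs no control because it is oxidised in the next step.

Step 7
Reactants: 11 4-bromo-1-[(4R)-2,2,4-trimethyl-1,3-dioxolan-4-yl]pent-4-en-2-ol
Product: 12 4-bromo-1-[(4R)-2,2,4-trimethyl-1,3-dioxolan-4-yl]pent-4-en-2-one
Conditions: Dess–Martin periodinane, pyridine, CH2Cl2, 0 °C
Reagents that add atoms: none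
Why: Buffered Dess–Martin oxidation should give the β,γ-unsaturated ketone without moving the alkene into conjugation.

Step 8
Reactants: 12 4-bromo-1-[(4R)-2,2,4-trimethyl-1,3-dioxolan-4-yl]pent-4-en-2-one; 13 acrolein
Product: 15 (3S,4R)-3-(1-bromoethenyl)-4-hydroxy-1-[(4R)-2,2,4-trimethyl-1,3-dioxolan-4-yl]hex-5-en-2-one, via Z-enol borinate 14 (not isolated)
Conditions: (−)-Ipc2BOTf, i-Pr2NEt, CH2Cl2, −78 °C; then 13, −78 → −20 °C; pH 7 buffer, MeOH, H2O2, 0 °C
Reagents that add atoms: none
Why: Paterson boron aldol, in which soft enolisation on the more acidic allylic C7 side gives the Z-enolate that adds to acrolein through a chair Zimmerman–Traxler transition state to give the 6,7-syn adduct, the isopinocampheyl ligands choosing the aldehyde face so that C6 and C7 are set under reagent control.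

Step 9
Reactants: 15 (3S,4R)-3-(1-bromoethenyl)-4-hydroxy-1-[(4R)-2,2,4-trimethyl-1,3-dioxolan-4-yl]hex-5-en-2-one; 3 (2S,3R)-2,3-dimethyloxirane-2-carbaldehyde
Product: 17 (3R,4R,5R)-4-(1-bromoethenyl)-5-hydroxy-6-[(4R)-2,2,4-trimethyl-1,3-dioxolan-4-yl]hex-1-en-3-yl (2S,3R)-2,3-dimethyloxirane-2-carboxylate, via hemiacetal 16 (not isolated)
Conditions: SmI2 (30 mol %), 3 (5 equiv), THF, −10 °C
Reagents that add atoms: none
Why: Evans–Tishchenko reduction, in which the O6 hemiacetal of aldehyde 3 delivers its hydride intramolecularly to the samarium-bound C8 ketone through a chair, which should set the 1,3-anti (8R) carbinol and leave the epoxy acyl group of the target on O6.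

Step 10
Reactants: 17 the ester alcohol from step 9
Product: 18 (3R,4S,5R)-4-(1-bromoethenyl)-5-[(tert-butyldimethylsilyl)oxy]-6-[(4R)-2,2,4-trimethyl-1,3-dioxolan-4-yl]hex-1-en-3-yl (2S,3R)-2,3-dimethyloxirane-2-carboxylate
Conditions: TBSOTf, 2,6-lutidine, CH2Cl2, −78 → 0 °C
Reagents that add atoms: tert-butyldimethylsilyl trifluoromethanesulfonate CC(C)(C)[Si](C)(C)OS(=O)(=O)C(F)(F)F
Why: Silylation with the silyl triflate masks the hindered C8 hydroxyl and stops 1,3-acyl migration from O6.

Step 11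
Reactants: 18 the silyl ether from step 10
Product: 19 (3R,4S,5R,7R)-4-(1-bromoethenyl)-5-[(tert-butyldimethylsilyl)oxy]-7,8-dihydroxy-7-methyloct-1-en-3-yl (2S,3R)-2,3-dimethyloxirane-2-carboxylate
Conditions: CeCl3·7H2O, (CO2H)2 (cat.), MeCN, rt
Reagents that add atoms: none
Why: Mild Lewis-acid-assisted hydrolysis of the terminal acetonide, which the secondary silyl ether, the epoxide and the ester should survive.

Step 12
Reactants: 19 the diol from step 11
Product: 20 (3R,4S,5R,7R)-4-(1-bromoethenyl)-5-[(tert-butyldimethylsilyl)oxy]-7-hydroxy-7-methyl-8-oxooct-1-en-3-yl (2S,3R)-2,3-dimethyloxirane-2-carboxylate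
Conditions: TEMPO (20 mol %), PhI(OAc)2, CH2Cl2, rt
Reagents that add atoms: none
Why: Chemoselective TEMPO oxidation of the primary alcohol (C1) to the aldehyde, the tertiary C10 hydroxyl being inert.

Step 13
Reactants: 20 the hydroxy aldehyde from step 12; 21 2-methylbut-1-en-3-yne
Product: 22 (3R,4S,5R,7R)-4-(1-bromoethenyl)-5-[(tert-butyldimethylsilyl)oxy]-7,8-dihydroxy-7,11-dimethyldodeca-1,11-dien-9-yn-3-yl (2S,3R)-2,3-dimethyloxirane-2-carboxylate (both C8 epimers of the chain)
Conditions: 21 (3.5 equiv), n-BuLi (3.3 equiv), THF, −78 °C; then 20; aq NH4Cl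
Reagents that add atoms: none
Why: 1,2-Addition of the lithium acetylide to the aldehyde at −78 °C should outrun attack on the hindered ester, and the new carbinol centre is removed in the next step.

Step 14
Reactants: 22 the propargylic diol from step 13
Product: 23 (3R,4S,5R,7R)-4-(1-bromoethenyl)-5-[(tert-butyldimethylsilyl)oxy]-7-hydroxy-7,11-dimethyl-8-oxododeca-1,11-dien-9-yn-3-yl (2S,3R)-2,3-dimethyloxirane-2-carboxylate
Conditions: IBX, DMSO, rt
Reagents that add atoms: none
Why: IBX oxidises the secondary propargylic alcohol to the ynone without cleaving the neighbouring tertiary glycol.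

Step 15
Reactants: 23 the hydroxy ynone from step 14
Product: 24 (3R,4S,5R)-4-(1-bromoethenyl)-5-[(tert-butyldimethylsilyl)oxy]-6-[(2R)-2-methyl-3-oxo-5-(prop-1-en-2-yl)-2,3-dihydrofuran-2-yl]hex-1-en-3-yl (2S,3R)-2,3-dimethyloxirane-2-carboxylate
Conditions: Ph3PAuCl (5 mol %), AgOTf (5 mol %), toluene, rt
Reagents that add atoms: none
Why: Gold-catalysed 5-endo-dig cycloisomerisation of the α′-hydroxy ynone gives the 3(2H)-furanone with C10 unchanged.

Step 16
Reactants: 24 the acyclic furanone from step 15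
Product: 25 silyl ether macrocycle: ten-membered carbocycle C1–C10 with the furanone oxygen bridging C3 and C10 (C1 ketone, C2=C3, 4Z-C4=C5, methyls on C4 and C10), 6-O-[(2S,3R)-2,3-dimethyloxirane-2-carbonyl], 7-(1-bromoethenyl), 8-OTBS; 6R,7S,8R,10R
Conditions: second-generation Hoveyda–Grubbs catalyst (15 mol %), toluene (1 mM), 100 °C
Reagents that add atoms: none
Why: Ring-closing metathesis between the C6 vinyl group and the furanone isopropenyl group closes the carbocycle at C4=C5, and the nine-membered oxa-bridged ring allows only the Z alkene.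

Step 17
Reactants: 25 silyl ether macrocycle
Product: 26 alcohol macrocycle: as 25 with free 8-OH; 6R,7R,8R,10R
Conditions: HF·pyridine, pyridine, THF, 0 °C → rt
Reagents that add atoms: none
Why: Buffered fluoride cleavage of the silyl ether should spare the epoxide, the ester and the furanone, and the hindered tertiary acyl group should resist migration to O8.

Step 18
Reactants: 26 alcohol macrocycle
Product: 27 mesylate macrocycle: as 25 with 8-OMs; 6R,7S,8R,10R
Conditions: MsCl, Et3N, CH2Cl2, −20 → 0 °C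
Reagents that add atoms: methanesulfonyl chloride CS(=O)(=O)Cl
Why: Sulfonylation of the secondary alcohol with retention places the leaving group on C8.

Step 19
Reactants: 27 mesylate macrocycle; 28 carbon dioxide
Product: 30 CNP0258430.2 (bicyclic core of 25 with the C7–C8 trans-fused α-methylene-γ-butyrolactone; 4Z,6R,7R,8S,10R), via alkenyl carboxylate 29 (not isolated)
Conditions: NiCl2(PPh3)2 (10 mol %), PPh3 (20 mol %), Mn powder (3 equiv), Et4NI (10 mol %), CO2 (1 atm), DMI, 25 °C; then 50 °C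
Reagents that add atoms: none
Why: NiCl2(PPh3)2 is reduced by manganese to zerovalent nickel, which inserts into the C11–Br bond; one-electron reduction by manganese gives a monovalent alkenylnickel that adds to CO2 and so forms C11–C12, the acrylate 29 leaving nickel as its manganese salt. On warming, a carboxylate oxygen of 29 displaces the C8 mesylate from the back in a 5-exo-tet SN2 closure, which forms O–C8 and the five-membered lactone ring. The closest known reactions are the nickel-catalysed reductive carboxylation of alkenyl halides and triflates with CO2 and manganese, and the lactonisation of carboxylate salts onto secondary sulfonates with inversion. The only new stereocentre, C8, is fixed by this inversion of the (8R)-mesylate set in step 9, so that O8 ends syn to C11 and the lactone is trans-fused to the ten-membered ring, while C7 is not touched. The step needs insertion at the alkenyl bromide ahead of the allylic ester, the epoxide and the sulfonate, which the far faster reaction of the C(sp2)–Br bond at room temperature should secure, and substitution ahead of elimination, which the weakly basic carboxylate and the five-membered transition state should secure.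

Compound list
1 | (E)-2-methylbut-2-en-1-ol | C/C=C(\C)CO | starting material
2 | [(2R,3R)-2,3-dimethyloxiran-2-yl]methanol | OC[C@@]1(C)O[C@@H]1C | intermediate
3 | (2S,3R)-2,3-dimethyloxirane-2-carbaldehyde | O=C[C@@]1(C)O[C@@H]1C | intermediate
4 | (S)-(2-methyloxiran-2-yl)methanol | C[C@]1(CO)CO1 | starting material
5 | vinylmagnesium bromide | C=C[Mg]Br | starting material
6 | (R)-2-methylpent-4-ene-1,2-diol | C=CC[C@@](CO)(C)O | intermediate
7 | (R)-2,2,4-trimethyl-4-(prop-2-en-1-yl)-1,3-dioxolane | C=CC[C@]1(C)COC(C)(C)O1 | intermediate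
8 | secondary ozonide of 7, (4R)-2,2,4-trimethyl-4-(1,2,4-trioxolan-3-ylmethyl)-1,3-dioxolane | C1OC(C[C@]2(C)COC(C)(C)O2)OO1 | intermediate (not isolated)
9 | 2-[(4R)-2,2,4-trimethyl-1,3-dioxolan-4-yl]acetaldehyde | O=CC[C@]1(C)COC(C)(C)O1 | intermediate
10 | 2,3-dibromoprop-1-ene | C=C(Br)CBr | starting material
11 | 4-bromo-1-[(4R)-2,2,4-trimethyl-1,3-dioxolan-4-yl]pent-4-en-2-ol (both carbinol epimers) | C=C(Br)CC(O)C[C@]1(C)COC(C)(C)O1 | intermediate
12 | 4-bromo-1-[(4R)-2,2,4-trimethyl-1,3-dioxolan-4-yl]pent-4-en-2-one | C=C(Br)CC(=O)C[C@]1(C)COC(C)(C)O1 | intermediate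
13 | acrolein | C=CC=O | starting material
14 | Z-enol diisopinocampheylborinate of 12 | C=C(Br)/C=C(/C[C@]1(C)COC(C)(C)O1)OB(C2CC3CC(C2C)C3(C)C)C2CC3CC(C2C)C3(C)C | intermediate (not isolated)
15 | (3S,4R)-3-(1-bromoethenyl)-4-hydroxy-1-[(4R)-2,2,4-trimethyl-1,3-dioxolan-4-yl]hex-5-en-2-one | C=C[C@@H](O)[C@H](C(Br)=C)C(=O)C[C@]1(C)COC(C)(C)O1 | intermediate
16 | hemiacetal of 15 (O6) and aldehyde 3 | C=C[C@@H](OC(O)[C@@]2(C)O[C@@H]2C)[C@H](C(Br)=C)C(=O)C[C@]1(C)COC(C)(C)O1 | intermediate (not isolated)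
17 | (3R,4R,5R)-4-(1-bromoethenyl)-5-hydroxy-6-[(4R)-2,2,4-trimethyl-1,3-dioxolan-4-yl]hex-1-en-3-yl (2S,3R)-2,3-dimethyloxirane-2-carboxylate | C=C[C@@H](OC(=O)[C@@]2(C)O[C@@H]2C)[C@H](C(Br)=C)[C@H](O)C[C@]1(C)COC(C)(C)O1 | intermediate
18 | (3R,4S,5R)-4-(1-bromoethenyl)-5-[(tert-butyldimethylsilyl)oxy]-6-[(4R)-2,2,4-trimethyl-1,3-dioxolan-4-yl]hex-1-en-3-yl (2S,3R)-2,3-dimethyloxirane-2-carboxylate | C=C[C@@H](OC(=O)[C@@]2(C)O[C@@H]2C)[C@H](C(Br)=C)[C@H](O[Si](C)(C)C(C)(C)C)C[C@]1(C)COC(C)(C)O1 | intermediate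
19 | (3R,4S,5R,7R)-4-(1-bromoethenyl)-5-[(tert-butyldimethylsilyl)oxy]-7,8-dihydroxy-7-methyloct-1-en-3-yl (2S,3R)-2,3-dimethyloxirane-2-carboxylate | C=C[C@@H](OC(=O)[C@@]2(C)O[C@@H]2C)[C@H](C(Br)=C)[C@H](O[Si](C)(C)C(C)(C)C)C[C@@](C)(O)CO | intermediate
20 | (3R,4S,5R,7R)-4-(1-bromoethenyl)-5-[(tert-butyldimethylsilyl)oxy]-7-hydroxy-7-methyl-8-oxooct-1-en-3-yl (2S,3R)-2,3-dimethyloxirane-2-carboxylate | C=C[C@@H](OC(=O)[C@@]2(C)O[C@@H]2C)[C@H](C(Br)=C)[C@H](O[Si](C)(C)C(C)(C)C)C[C@@](C)(O)C=O | intermediate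
21 | 2-methylbut-1-en-3-yne | C=C(C)C#C | starting material
22 | (3R,4S,5R,7R)-4-(1-bromoethenyl)-5-[(tert-butyldimethylsilyl)oxy]-7,8-dihydroxy-7,11-dimethyldodeca-1,11-dien-9-yn-3-yl (2S,3R)-2,3-dimethyloxirane-2-carboxylate (both C8 epimers) | C=C[C@@H](OC(=O)[C@@]2(C)O[C@@H]2C)[C@H](C(Br)=C)[C@H](O[Si](C)(C)C(C)(C)C)C[C@@](C)(O)C(O)C#CC(C)=C | intermediate
23 | (3R,4S,5R,7R)-4-(1-bromoethenyl)-5-[(tert-butyldimethylsilyl)oxy]-7-hydroxy-7,11-dimethyl-8-oxododeca-1,11-dien-9-yn-3-yl (2S,3R)-2,3-dimethyloxirane-2-carboxylate | C=C[C@@H](OC(=O)[C@@]2(C)O[C@@H]2C)[C@H](C(Br)=C)[C@H](O[Si](C)(C)C(C)(C)C)C[C@@](C)(O)C(=O)C#CC(C)=C | intermediate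
24 | (3R,4S,5R)-4-(1-bromoethenyl)-5-[(tert-butyldimethylsilyl)oxy]-6-[(2R)-2-methyl-3-oxo-5-(prop-1-en-2-yl)-2,3-dihydrofuran-2-yl]hex-1-en-3-yl (2S,3R)-2,3-dimethyloxirane-2-carboxylate | C=C[C@@H](OC(=O)[C@@]2(C)O[C@@H]2C)[C@H](C(Br)=C)[C@H](O[Si](C)(C)C(C)(C)C)C[C@@]1(C)OC(C(C)=C)=CC1=O | intermediate
25 | silyl ether macrocycle (furanone-bridged ten-membered ring, 4Z; 6-O-epoxy ester, 7-(1-bromoethenyl), 8-OTBS; 6R,7S,8R,10R) | C=C(Br)[C@@H]1[C@H](O[Si](C)(C)C(C)(C)C)C[C@@]2(C)OC(=CC2=O)/C(C)=C\[C@H]1OC(=O)[C@@]3(C)O[C@@H]3C | intermediate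
26 | alcohol macrocycle (as 25, 8-OH; 6R,7R,8R,10R) | C=C(Br)[C@@H]1[C@H](O)C[C@@]2(C)OC(=CC2=O)/C(C)=C\[C@H]1OC(=O)[C@@]3(C)O[C@@H]3C | intermediate
27 | mesylate macrocycle (as 25, 8-OMs; 6R,7S,8R,10R) | C=C(Br)[C@@H]1[C@H](OS(C)(=O)=O)C[C@@]2(C)OC(=CC2=O)/C(C)=C\[C@H]1OC(=O)[C@@]3(C)O[C@@H]3C | intermediate
28 | carbon dioxide | O=C=O | starting material
29 | alkenyl carboxylate of 27 (C11–CO2−, manganese salt) | C=C(C(=O)[O-])[C@@H]1[C@H](OS(C)(=O)=O)C[C@@]2(C)OC(=CC2=O)/C(C)=C\[C@H]1OC(=O)[C@@]3(C)O[C@@H]3C | intermediate (not isolated)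
30 | CNP0258430.2 (4Z,6R,7R,8S,10R; ester 2S,3R) | C=C1C(=O)O[C@H]2C[C@@]3(C)OC(=CC3=O)/C(C)=C\[C@@H](OC(=O)[C@@]3(C)O[C@@H]3C)[C@H]12 | target

Total step count: 19. Longest linear sequence: 17 steps (steps 3–19, from 4).

Steps most likely to fail

Step 19. Zerovalent nickel may insert into the allylic C6–O bond or open the epoxide reductively instead of reacting only at the alkenyl bromide. The carboxylate may also close too slowly, so that elimination of the mesylate or halide exchange at C8 takes over. The fallback closes the lactone from the acyl side with CO. It sets out from alcohol 26: a Mitsunobu reaction (PPh3, diisopropyl azodicarboxylate, chloroacetic acid) inverts C8 and gives the (8S)-chloroacetate F1. Thiourea in EtOH/pyridine removes the chloroacetyl group to give the (8S)-alcohol F2. Palladium-catalysed carbonylative lactonisation (Pd(PPh3)4, CO, Et3N, MeCN, 60 °C) then forms C11–C12 and the acyl C12–O bond with retention at C8 and comes back to the route at 30.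

Step 16. The unhindered vinyl group may oligomerise by cross-metathesis, or the ruthenium carbene may fail to engage the electron-poor isopropenyl group while the chain is still flexible. The fallback changes the order of ring formation so that the lactone pre-organises the chain. It sets out from 24: desilylation (HF·pyridine) gives the acyclic alcohol F3, mesylation gives the acyclic mesylate F4, and the nickel-catalysed carboxylative lactonisation of step 19 gives the acyclic trans-lactone F5. Ring-closing metathesis of F5 with the same ruthenium catalyst closes C4=C5 last and comes back to the route at 30.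

Step 9. SmI2 may open the epoxide of aldehyde 3 reductively, hemiacetal formation with this α-quaternary aldehyde may be slow, or the acyl group may migrate from O6 to O8 under the samarium alkoxide. The fallback separates reduction from acylation. It sets out from 15: Evans–Tishchenko reduction with benzaldehyde gives the O6 benzoate F6, silylation (TBSOTf, 2,6-lutidine) gives the silyl ether benzoate F7, and i-Bu2AlH at −78 °C removes the benzoate to give the C6 alcohol F8. Aldehyde 3 is oxidised (NaClO2, NaH2PO4, 2-methylbut-2-ene) to the epoxy acid F9, and Yamaguchi esterification of F8 with F9 (2,4,6-trichlorobenzoyl chloride, Et3N, DMAP) comes back to the route at 18.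

Further compounds
F1 | step 19 | (8S)-chloroacetate, C8-inverted chloroacetyl ester of 26 | C=C(Br)[C@@H]1[C@@H](OC(=O)CCl)C[C@@]2(C)OC(=CC2=O)/C(C)=C\[C@H]1OC(=O)[C@@]3(C)O[C@@H]3C
F2 | step 19 | (8S)-alcohol, C8 epimer of 26 | C=C(Br)[C@@H]1[C@@H](O)C[C@@]2(C)OC(=CC2=O)/C(C)=C\[C@H]1OC(=O)[C@@]3(C)O[C@@H]3C
F3 | step 16 | (3R,4R,5R)-4-(1-bromoethenyl)-5-hydroxy-6-[(2R)-2-methyl-3-oxo-5-(prop-1-en-2-yl)-2,3-dihydrofuran-2-yl]hex-1-en-3-yl (2S,3R)-2,3-dimethyloxirane-2-carboxylate | C=C[C@@H](OC(=O)[C@@]2(C)O[C@@H]2C)[C@H](C(Br)=C)[C@H](O)C[C@@]1(C)OC(C(C)=C)=CC1=O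
F4 | step 16 | (3R,4S,5R)-4-(1-bromoethenyl)-5-[(methanesulfonyl)oxy]-6-[(2R)-2-methyl-3-oxo-5-(prop-1-en-2-yl)-2,3-dihydrofuran-2-yl]hex-1-en-3-yl (2S,3R)-2,3-dimethyloxirane-2-carboxylate | C=C[C@@H](OC(=O)[C@@]2(C)O[C@@H]2C)[C@H](C(Br)=C)[C@H](OS(C)(=O)=O)C[C@@]1(C)OC(C(C)=C)=CC1=O
F5 | step 16 | acyclic trans-α-methylene-γ-butyrolactone (lactone on C7/C8, C6 vinyl and furanone isopropenyl still open; 6R,7R,8S,10R) | C=C[C@@H](OC(=O)[C@@]2(C)O[C@@H]2C)[C@@H]3C(=C)C(=O)O[C@H]3C[C@@]1(C)OC(C(C)=C)=CC1=O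
F6 | step 9 | (3R,4R,5R)-4-(1-bromoethenyl)-5-hydroxy-6-[(4R)-2,2,4-trimethyl-1,3-dioxolan-4-yl]hex-1-en-3-yl benzoate | C=C[C@@H](OC(=O)c2ccccc2)[C@H](C(Br)=C)[C@H](O)C[C@]1(C)COC(C)(C)O1
F7 | step 9 | (3R,4S,5R)-4-(1-bromoethenyl)-5-[(tert-butyldimethylsilyl)oxy]-6-[(4R)-2,2,4-trimethyl-1,3-dioxolan-4-yl]hex-1-en-3-yl benzoate | C=C[C@@H](OC(=O)c2ccccc2)[C@H](C(Br)=C)[C@H](O[Si](C)(C)C(C)(C)C)C[C@]1(C)COC(C)(C)O1
F8 | step 9 | (3R,4S,5R)-4-(1-bromoethenyl)-5-[(tert-butyldimethylsilyl)oxy]-6-[(4R)-2,2,4-trimethyl-1,3-dioxolan-4-yl]hex-1-en-3-ol | C=C[C@@H](O)[C@H](C(Br)=C)[C@H](O[Si](C)(C)C(C)(C)C)C[C@]1(C)COC(C)(C)O1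
F9 | step 9 | (2S,3R)-2,3-dimethyloxirane-2-carboxylic acid | OC(=O)[C@@]1(C)O[C@@H]1C
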